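**Retrosynthetic overview**
- Target ⇒ hydrogenolysis of four benzyl ethers from a benzyl-protected epicatechin gallate that already carries the ester.
- Ring C (the only ring formed; rings A and B and the galloyl ring are bought) ⇒ intramolecular reductive etherification of an open-chain α-galloyloxy aryl ketone by the ortho phenol of ring A; C2 is set from C3.
- Ester ⇒ Steglich coupling of an (R)-α-hydroxy ketone with tri-O-benzylgallic acid.
- C2–C3 bond (key step) ⇒ enantioselective carbene-catalysed cross-benzoin: the ring B aldehyde acts as acyl anion equivalent (Breslow intermediate) and adds to a ring A arylacetaldehyde, setting C3.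
- Arylacetaldehyde ⇒ PMB protection and one-carbon homologation of 2,4,6-trihydroxybenzaldehyde.

Assumption: the target is the (2R,3R) enantiomer written in the SMILES. The (5S) triazolium salt (from L-pyroglutamic acid) is taken to be the antipode that gives (R)-benzoin from benzaldehyde, i.e. Si-face attack on the acceptor. The configuration of the ketol is checked by Mosher ester analysis on the first run, and the (5R) salt is used if the sense is opposite.

**Step 1**
Reactants: 1 2,4,6-trihydroxybenzaldehyde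
Product: 2 2,4,6-tris[(4-methoxybenzyl)oxy]benzaldehyde
Conditions: 4-methoxybenzyl chloride (3.6 equiv), K2CO3 (4.5 equiv), Bu4NI (0.1 equiv), DMF, 60 °C
Reagents that add atoms: 4-methoxybenzyl chloride, COc1ccc(CCl)cc1
Why: Williamson ether synthesis, in which the formyl group deactivates the ring against C-alkylation and gentle heating also alkylates the hydrogen-bonded ortho hydroxyls.

**Step 2**
Reactants: 2 2,4,6-tris[(4-methoxybenzyl)oxy]benzaldehyde
Product: 4 2-{2,4,6-tris[(4-methoxybenzyl)oxy]phenyl}acetaldehyde, via enol ether 3 (not isolated)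
Conditions: (methoxymethyl)triphenylphosphonium chloride (1.5 equiv), KOtBu (1.45 equiv), THF, 0 °C → rt; then 1 M aq. HCl–THF (1:4), 0 °C → rt, 1 h; used at once
Reagents that add atoms: (methoxymethyl)triphenylphosphonium chloride, COC[P+](c1ccccc1)(c1ccccc1)c1ccccc1.[Cl-]; water, O
Why: Wittig methoxymethylenation followed by mild hydrolysis of the enol ether is the standard one-carbon homologation of an aryl aldehyde to an arylacetaldehyde, and aryl PMB ethers tolerate brief dilute aqueous acid.

**Step 3**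
Reactants: 4 2-{2,4,6-tris[(4-methoxybenzyl)oxy]phenyl}acetaldehyde; 5 3-(benzyloxy)-4-methoxybenzaldehyde
Product: 6 (2R)-1-[3-(benzyloxy)-4-methoxyphenyl]-2-hydroxy-3-{2,4,6-tris[(4-methoxybenzyl)oxy]phenyl}propan-1-one
Conditions: 5 (3.0 equiv), (5S)-5-[hydroxy(diphenyl)methyl]-2-(pentafluorophenyl)-6,7-dihydro-5H-pyrrolo[2,1-c][1,2,4]triazol-2-ium tetrafluoroborate (10 mol%), Rb2CO3 (10 mol%), THF, 0 °C, argon; 4 added by syringe pump over 8 h, then 4 h at 0 °C; excess 5 recovered
Reagents that add atoms: none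
Why: Proposed new method: the triazolylidene adds to 5, whose conjugated Breslow intermediate (the acyl anion equivalent at C2) dominates because 5 is in excess and 4 is kept at low concentration, and this nucleophile attacks the Si face of the far more electrophilic aliphatic aldehyde 4, held by the hydrogen bond of the catalyst hydroxyl, to set C3 as (R); electron-rich 5 is a poor acceptor, so its homo-benzoin is slow and reversible, and the aryl-conjugated cross ketol is also the thermodynamically preferred regioisomer; the closest known reactions are the highly enantioselective triazolium-catalysed benzoin condensation, thiazolium-catalysed cross-acyloin couplings of aromatic donors with aliphatic acceptors, and thiamine-dependent lyases that give (R)-2-hydroxy-1-aryl ketones.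

**Step 4**
Reactants: 6 (2R)-1-[3-(benzyloxy)-4-methoxyphenyl]-2-hydroxy-3-{2,4,6-tris[(4-methoxybenzyl)oxy]phenyl}propan-1-one; 7 3,4,5-tris(benzyloxy)benzoic acid
Product: 8 (2R)-1-[3-(benzyloxy)-4-methoxyphenyl]-1-oxo-3-{2,4,6-tris[(4-methoxybenzyl)oxy]phenyl}propan-2-yl 3,4,5-tris(benzyloxy)benzoate
Conditions: 7 (1.3 equiv), N,N'-dicyclohexylcarbodiimide (DCC, 1.4 equiv), 4-(dimethylamino)pyridine (0.05 equiv), CH2Cl2, 0 °C
Reagents that add atoms: none
Why: Steglich esterification acylates the secondary hydroxyl without touching the C3–O bond, so the (R) configuration is retained, and low temperature with only catalytic base limits enolisation of the α-acyloxy ketone.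

**Step 5**
Reactants: 8 (2R)-1-[3-(benzyloxy)-4-methoxyphenyl]-1-oxo-3-{2,4,6-tris[(4-methoxybenzyl)oxy]phenyl}propan-2-yl 3,4,5-tris(benzyloxy)benzoate
Product: 11 (2R,3R)-2-[3-(benzyloxy)-4-methoxyphenyl]-5,7-dihydroxy-3,4-dihydro-2H-chromen-3-yl 3,4,5-tris(benzyloxy)benzoate, via triphenol ketone 9 (not isolated), via cyclic hemiketal 10 (not isolated)
Conditions: Et3SiH (10 equiv), CF3CO2H–CH2Cl2 (1:4), 0 °C → rt
Reagents that add atoms: none
Why: CF3CO2H cleaves the three aryl PMB ethers (Et3SiH reduces the PMB cations to 4-methylanisole), the freed ortho phenol closes onto the ketone, and the ring C oxocarbenium ion is reduced by Et3SiH (intramolecular reductive etherification, an ionic hydrogenation); hydride adds to C2 anti to the C3 gallate, which sits pseudoaxial and can bridge as an acyloxonium ion, so H-2 ends trans to O-3 and the aryl group cis to the ester, giving (2R,3R).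

**Step 6**
Reactants: 11 (2R,3R)-2-[3-(benzyloxy)-4-methoxyphenyl]-5,7-dihydroxy-3,4-dihydro-2H-chromen-3-yl 3,4,5-tris(benzyloxy)benzoate
Product: 12 4'-O-methylepicatechin-3-O-gallate
Conditions: H2 (1 atm), Pd(OH)2/C (20 wt%), THF–MeOH (1:1), rt
Reagents that add atoms: none
Why: Catalytic hydrogenolysis removes the four benzyl ethers while the ester, the methyl ether, the ring C ether and both stereocentres are untouched, as is routine for catechin gallates.

**Compound list**
1 | 2,4,6-trihydroxybenzaldehyde | O=Cc1c(O)cc(O)cc1O | starting material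
2 | 2,4,6-tris[(4-methoxybenzyl)oxy]benzaldehyde | O=Cc1c(OCc2ccc(OC)cc2)cc(OCc2ccc(OC)cc2)cc1OCc1ccc(OC)cc1 | intermediate
3 | 2-(2-methoxyethenyl)-1,3,5-tris[(4-methoxybenzyl)oxy]benzene (enol ether, E/Z mixture, formed in the flask) | COC=Cc1c(OCc2ccc(OC)cc2)cc(OCc2ccc(OC)cc2)cc1OCc1ccc(OC)cc1 | intermediate
4 | 2-{2,4,6-tris[(4-methoxybenzyl)oxy]phenyl}acetaldehyde | O=CCc1c(OCc2ccc(OC)cc2)cc(OCc2ccc(OC)cc2)cc1OCc1ccc(OC)cc1 | intermediate
5 | 3-(benzyloxy)-4-methoxybenzaldehyde | COc1ccc(C=O)cc1OCc1ccccc1 | starting material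
6 | (2R)-1-[3-(benzyloxy)-4-methoxyphenyl]-2-hydroxy-3-{2,4,6-tris[(4-methoxybenzyl)oxy]phenyl}propan-1-one | COc1ccc(C(=O)[C@H](O)Cc2c(OCc3ccc(OC)cc3)cc(OCc3ccc(OC)cc3)cc2OCc2ccc(OC)cc2)cc1OCc1ccccc1 | intermediate
7 | 3,4,5-tris(benzyloxy)benzoic acid | OC(=O)c1cc(OCc2ccccc2)c(OCc2ccccc2)c(OCc2ccccc2)c1 | starting material
8 | (2R)-1-[3-(benzyloxy)-4-methoxyphenyl]-1-oxo-3-{2,4,6-tris[(4-methoxybenzyl)oxy]phenyl}propan-2-yl 3,4,5-tris(benzyloxy)benzoate | COc1ccc(C(=O)[C@H](OC(=O)c2cc(OCc3ccccc3)c(OCc3ccccc3)c(OCc3ccccc3)c2)Cc2c(OCc3ccc(OC)cc3)cc(OCc3ccc(OC)cc3)cc2OCc2ccc(OC)cc2)cc1OCc1ccccc1 | intermediate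
9 | (2R)-1-[3-(benzyloxy)-4-methoxyphenyl]-1-oxo-3-(2,4,6-trihydroxyphenyl)propan-2-yl 3,4,5-tris(benzyloxy)benzoate (triphenol ketone, formed in the flask) | COc1ccc(C(=O)[C@H](OC(=O)c2cc(OCc3ccccc3)c(OCc3ccccc3)c(OCc3ccccc3)c2)Cc2c(O)cc(O)cc2O)cc1OCc1ccccc1 | intermediate
10 | (3R)-2-[3-(benzyloxy)-4-methoxyphenyl]-2,5,7-trihydroxy-3,4-dihydro-2H-chromen-3-yl 3,4,5-tris(benzyloxy)benzoate (cyclic hemiketal, both C2 epimers, formed in the flask) | COc1ccc(C2(O)Oc3cc(O)cc(O)c3C[C@H]2OC(=O)c2cc(OCc3ccccc3)c(OCc3ccccc3)c(OCc3ccccc3)c2)cc1OCc1ccccc1 | intermediate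
11 | (2R,3R)-2-[3-(benzyloxy)-4-methoxyphenyl]-5,7-dihydroxy-3,4-dihydro-2H-chromen-3-yl 3,4,5-tris(benzyloxy)benzoate | COc1ccc([C@H]2Oc3cc(O)cc(O)c3C[C@H]2OC(=O)c2cc(OCc3ccccc3)c(OCc3ccccc3)c(OCc3ccccc3)c2)cc1OCc1ccccc1 | intermediate
12 | 4'-O-methylepicatechin-3-O-gallate, (2R,3R)-5,7-dihydroxy-2-(3-hydroxy-4-methoxyphenyl)-3,4-dihydro-2H-chromen-3-yl 3,4,5-trihydroxybenzoate | COc1ccc([C@H]2Oc3cc(O)cc(O)c3C[C@H]2OC(=O)c2cc(O)c(O)c(O)c2)cc1O | target

**Step count and risks**
Total steps: 6. Longest linear sequence: 6 steps (1 → 2 → 4 → 6 → 8 → 11 → 12); 5 and 7 are purchased and enter at steps 3 and 4.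

The three steps most likely to fail:

Step 3 (cross-benzoin) is the main risk. The two aldehydes may exchange donor and acceptor roles, 4 may self-condense or undergo aldol reaction, and the enantiomeric excess may be modest or erode by enolisation of 6. Fallback, setting out from 5 and rejoining at 6: the donor is fixed stoichiometrically as an acylsilane. Thioacetalisation of 5 with propane-1,3-dithiol and BF3·OEt2 gives 2-[3-(benzyloxy)-4-methoxyphenyl]-1,3-dithiane F1. Treatment with n-BuLi and then Et3SiCl gives {2-[3-(benzyloxy)-4-methoxyphenyl]-1,3-dithian-2-yl}triethylsilane F2. MeI and CaCO3 in aqueous MeCN unmask [3-(benzyloxy)-4-methoxyphenyl](triethylsilyl)methanone F3. A catalytic amount of the lithium salt of the cyclic phosphite of 2,2-dimethyl-α,α,α′,α′-tetrakis(2-fluorophenyl)-1,3-dioxolane-4,5-dimethanol (the (4R,5R) or (4S,5S) antipode, chosen for the (R) product) adds to F3. Brook rearrangement then gives a silyloxy phosphonate carbanion that can only act as the acyl donor. Its addition to 4 with silyl transfer gives (2R)-1-[3-(benzyloxy)-4-methoxyphenyl]-2-[(triethylsilyl)oxy]-3-{2,4,6-tris[(4-methoxybenzyl)oxy]phenyl}propan-1-one F4 (asymmetric cross silyl benzoin). AcOH–THF–H2O removes the silyl group to give 6.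

Step 5 (PMB removal and reductive ring closure) is the second risk. PMB cations may C-alkylate the very electron-rich ring A, C3 may epimerise through the flav-2-ene enol ester (which would lower the enantiomeric excess), and the ketone or the product may be over-reduced. Fallback, setting out from 8 and rejoining at the target 12: all benzylic ethers are removed first without any cation. H2 with Pd(OH)2/C in THF–MeOH cleaves the three PMB and four benzyl ethers to give (2R)-1-(3-hydroxy-4-methoxyphenyl)-1-oxo-3-(2,4,6-trihydroxyphenyl)propan-2-yl 3,4,5-trihydroxybenzoate F5, present largely as its hemiketal. Et3SiH with BF3·OEt2 in MeCN at −30 °C then closes ring C by the same anti hydride delivery and gives 12 directly, bypassing 11.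

Step 2 (homologation) is the third risk. PMB ethers may be partly lost in aqueous acid, and the electron-rich arylacetaldehyde 4 is prone to enolisation, aldol reaction and air oxidation. Fallback, setting out from 2 and rejoining at 4: Corey–Chaykovsky methylenation with trimethylsulfonium iodide and NaH in DMSO–THF gives 2-{2,4,6-tris[(4-methoxybenzyl)oxy]phenyl}oxirane F6. A Meinwald rearrangement with catalytic InCl3 in THF (benzylic cation, 1,2-hydride shift) then gives 4 under non-aqueous, nearly neutral conditions, and the solution is used directly in step 3.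

**Further compounds**
F1 | step 3 | 2-[3-(benzyloxy)-4-methoxyphenyl]-1,3-dithiane | COc1ccc(C2SCCCS2)cc1OCc1ccccc1
F2 | step 3 | {2-[3-(benzyloxy)-4-methoxyphenyl]-1,3-dithian-2-yl}triethylsilane | COc1ccc(C2([Si](CC)(CC)CC)SCCCS2)cc1OCc1ccccc1
F3 | step 3 | [3-(benzyloxy)-4-methoxyphenyl](triethylsilyl)methanone | COc1ccc(C(=O)[Si](CC)(CC)CC)cc1OCc1ccccc1
F4 | step 3 | (2R)-1-[3-(benzyloxy)-4-methoxyphenyl]-2-[(triethylsilyl)oxy]-3-{2,4,6-tris[(4-methoxybenzyl)oxy]phenyl}propan-1-one | COc1ccc(C(=O)[C@H](O[Si](CC)(CC)CC)Cc2c(OCc3ccc(OC)cc3)cc(OCc3ccc(OC)cc3)cc2OCc2ccc(OC)cc2)cc1OCc1ccccc1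
F5 | step 5 | (2R)-1-(3-hydroxy-4-methoxyphenyl)-1-oxo-3-(2,4,6-trihydroxyphenyl)propan-2-yl 3,4,5-trihydroxybenzoate | COc1ccc(C(=O)[C@H](OC(=O)c2cc(O)c(O)c(O)c2)Cc2c(O)cc(O)cc2O)cc1O
F6 | step 2 | 2-{2,4,6-tris[(4-methoxybenzyl)oxy]phenyl}oxirane (racemic) | C1OC1c1c(OCc2ccc(OC)cc2)cc(OCc2ccc(OC)cc2)cc1OCc1ccc(OC)cc1
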